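**Retrosynthetic overview**
1. The target comes from global hydrogenolysis of a tetra-O-benzyl precursor; its two para aryl esters are disconnected in turn, first the (S)-3-acetoxybutanoate (Steglich esterification), then the 3-phenylpropanoate.
2. The two para phenols of the central ring are told apart by a MOM/TBS pair; the terphenyl is cut by a twofold Suzuki coupling into a 3,6-dibromo-1,2,4,5-tetraoxygenated benzene and 4-(benzyloxy)phenylboronic acid.
3. The central ring comes from 2,5-dihydroxybenzaldehyde: Baeyer–Villiger (Dakin-type) oxidation gives the first para oxygen (as OMOM), regioselective bromination then borylation–oxidation gives the second (as OTBS).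
4. (S)-3-Acetoxybutanoic acid comes from benzyl acetoacetate by ketoreductase-catalysed asymmetric reduction, acetylation and hydrogenolysis.
5. Ring order: no ring is built; all three benzene rings are bought, the central ring is fully functionalised first, and both outer rings are then attached in one step.

Assumption: the single stereocentre is (S) as read from the SMILES, and a commercial (S)-selective (Prelog-type) ketoreductase that recycles NADPH with isopropanol is used.

**Route**

Step 1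
Reactants: 1 benzyl acetoacetate (benzyl 3-oxobutanoate)
Product: 2 benzyl (3S)-3-hydroxybutanoate
Conditions: ketoreductase (KRED, (S)-selective), NADP+ (cat.), i-PrOH (10% v/v), KH2PO4/K2HPO4 buffer pH 7.0, 30 °C
Reagents that add atoms: none
Why: Biocatalytic asymmetric ketone reduction in which the ketoreductase delivers hydride from NADPH (recycled by i-PrOH) to the re face of the β-keto ester (Prelog selectivity), setting the (S) carbinol centre in high ee.

Step 2
Reactants: 2 benzyl (3S)-3-hydroxybutanoate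
Product: 3 benzyl (3S)-3-(acetyloxy)butanoate
Conditions: Ac2O, pyridine, DMAP (cat.), CH2Cl2, 0 °C → rt
Reagents that add atoms: acetic anhydride, CC(=O)OC(C)=O
Why: DMAP-catalysed O-acetylation of the secondary alcohol breaks no bond at the stereocentre, so (S) is retained.

Step 3
Reactants: 3 benzyl (3S)-3-(acetyloxy)butanoate
Product: 4 (3S)-3-(acetyloxy)butanoic acid
Conditions: H2 (1 atm), 10% Pd/C, EtOAc, rt
Reagents that add atoms: none
Why: Hydrogenolysis of the benzyl ester frees the acid under neutral conditions that leave the acetate and the stereocentre untouched.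

Step 4
Reactants: 5 2,5-dihydroxybenzaldehyde
Product: 6 2,5-bis(benzyloxy)benzaldehyde
Conditions: BnBr (2.4 equiv), K2CO3, DMF, 60 °C, N2
Reagents that add atoms: benzyl bromide, BrCc1ccccc1
Why: Williamson ether synthesis alkylates both phenols with excess benzyl bromide.

Step 5
Reactants: 6 2,5-bis(benzyloxy)benzaldehyde
Product: 8 2,5-bis(benzyloxy)phenol, via 2,5-bis(benzyloxy)phenyl formate 7 (not isolated)
Conditions: mCPBA, CH2Cl2, 0 °C → rt; then KOH, MeOH/H2O, rt; aq HCl work-up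
Reagents that add atoms: 3-chloroperoxybenzoic acid (mCPBA), OOC(=O)c1cccc(Cl)c1
Why: Baeyer–Villiger (Dakin-type) oxidation, in which the electron-rich aryl group migrates to give the aryl formate that is saponified to the phenol.

Step 6
Reactants: 8 2,5-bis(benzyloxy)phenol
Product: 9 1,4-bis(benzyloxy)-2-(methoxymethoxy)benzene
Conditions: NaH, DMF, 0 °C; then MOMCl, 0 °C → rt
Reagents that add atoms: chloromethyl methyl ether (MOMCl), COCCl
Why: O-alkylation of the sodium phenoxide gives the MOM acetal, which is stable to the organolithium, bromination and coupling steps ahead.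

Step 7
Reactants: 9 1,4-bis(benzyloxy)-2-(methoxymethoxy)benzene
Product: 10 1,4-bis(benzyloxy)-2-bromo-5-(methoxymethoxy)benzene
Conditions: NBS (1.05 equiv), MeCN, 0 °C → rt, dark
Reagents that add atoms: N-bromosuccinimide, BrN1C(=O)CCC1=O
Why: Electrophilic aromatic bromination goes to the one unhindered position that is para to OMOM and ortho to OBn, as is usual for 1,2,4-trialkoxybenzenes.

Step 8
Reactants: 10 1,4-bis(benzyloxy)-2-bromo-5-(methoxymethoxy)benzene
Product: 13 2,5-bis(benzyloxy)-4-(methoxymethoxy)phenol, via aryllithium 11 (not isolated), via dimethyl arylboronate 12 (not isolated)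
Conditions: n-BuLi, THF, −78 °C; B(OMe)3, −78 → 0 °C; then AcOH, 30% aq H2O2, 0 °C → rt
Reagents that add atoms: n-butyllithium, [Li]CCCC (Li of 11); trimethyl borate, COB(OC)OC (B(OMe)2 of 12); hydrogen peroxide, OO (phenol O of 13)
Why: Bromine–lithium exchange, borylation and oxidative C–B to C–O cleavage install the second oxygen exactly para to the first.

Step 9
Reactants: 13 2,5-bis(benzyloxy)-4-(methoxymethoxy)phenol
Product: 14 tert-butyl{[2,5-bis(benzyloxy)-4-(methoxymethoxy)phenyl]oxy}dimethylsilane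
Conditions: TBSCl, imidazole, DMF, rt
Reagents that add atoms: tert-butyldimethylsilyl chloride, CC(C)(C)[Si](C)(C)Cl
Why: Silylation of the phenol gives a TBS ether that is orthogonal to both the MOM and the benzyl ethers.

Step 10
Reactants: 14 tert-butyl{[2,5-bis(benzyloxy)-4-(methoxymethoxy)phenyl]oxy}dimethylsilane
Product: 15 tert-butyl{[2,5-bis(benzyloxy)-3,6-dibromo-4-(methoxymethoxy)phenyl]oxy}dimethylsilane
Conditions: NBS (2.2 equiv), DMF, 0 °C → rt, dark
Reagents that add atoms: N-bromosuccinimide, BrN1C(=O)CCC1=O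
Why: Twofold electrophilic aromatic bromination at the only two free ring positions, each activated by two ortho oxygen substituents.

Step 11
Reactants: 15 tert-butyl{[2,5-bis(benzyloxy)-3,6-dibromo-4-(methoxymethoxy)phenyl]oxy}dimethylsilane; 16 4-(benzyloxy)phenylboronic acid (3.0 equiv)
Product: 17 tert-butyl{[3',4,4'',6'-tetrakis(benzyloxy)-5'-(methoxymethoxy)-[1,1':4',1''-terphenyl]-2'-yl]oxy}dimethylsilane
Conditions: Pd(OAc)2 (5 mol%), SPhos (10 mol%), K3PO4, toluene/H2O (10:1), 90 °C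
Reagents that add atoms: none
Why: Twofold Suzuki–Miyaura coupling in which the electron-rich biarylphosphine SPhos promotes oxidative addition into the hindered, electron-rich C–Br bonds; any TBS loss is harmless because the next step removes it.

Step 12
Reactants: 17 tert-butyl{[3',4,4'',6'-tetrakis(benzyloxy)-5'-(methoxymethoxy)-[1,1':4',1''-terphenyl]-2'-yl]oxy}dimethylsilane
Product: 18 3',4,4'',6'-tetrakis(benzyloxy)-5'-(methoxymethoxy)-[1,1':4',1''-terphenyl]-2'-ol
Conditions: Bu4NF, AcOH (1:1), THF, 0 °C → rt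
Reagents that add atoms: none
Why: Fluoride-mediated desilylation cleaves only the aryl silyl ether, while MOM and benzyl ethers are inert and acetic acid buffers the phenoxide.

Step 13
Reactants: 18 3',4,4'',6'-tetrakis(benzyloxy)-5'-(methoxymethoxy)-[1,1':4',1''-terphenyl]-2'-ol; 19 3-phenylpropanoyl chloride
Product: 20 3',4,4'',6'-tetrakis(benzyloxy)-5'-(methoxymethoxy)-[1,1':4',1''-terphenyl]-2'-yl 3-phenylpropanoate
Conditions: Et3N, DMAP (cat.), CH2Cl2, 0 °C → rt
Reagents that add atoms: none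
Why: DMAP-catalysed O-acylation of the hindered phenol with the acid chloride installs the first, robust ester.

Step 14
Reactants: 20 3',4,4'',6'-tetrakis(benzyloxy)-5'-(methoxymethoxy)-[1,1':4',1''-terphenyl]-2'-yl 3-phenylpropanoate
Product: 21 3',4,4'',6'-tetrakis(benzyloxy)-5'-hydroxy-[1,1':4',1''-terphenyl]-2'-yl 3-phenylpropanoate
Conditions: TFA/CH2Cl2 (1:5), 0 °C → rt; aq NaHCO3 work-up
Reagents that add atoms: none
Why: Acid-catalysed acetal cleavage removes the MOM group while the aryl ester and benzyl ethers survive; the freed phenol is para to the ester, so no acyl migration is possible.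

Step 15
Reactants: 21 3',4,4'',6'-tetrakis(benzyloxy)-5'-hydroxy-[1,1':4',1''-terphenyl]-2'-yl 3-phenylpropanoate; 4 (3S)-3-(acetyloxy)butanoic acid (1.5 equiv)
Product: 22 3',4,4'',6'-tetrakis(benzyloxy)-5'-[(3-phenylpropanoyl)oxy]-[1,1':4',1''-terphenyl]-2'-yl (3S)-3-(acetyloxy)butanoate
Conditions: DCC, DMAP (0.2 equiv), CH2Cl2, 0 °C → rt
Reagents that add atoms: none
Why: Steglich esterification at low temperature acylates the phenol; the stereocentre is β to the activated carbonyl and is not touched.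

Step 16
Reactants: 22 3',4,4'',6'-tetrakis(benzyloxy)-5'-[(3-phenylpropanoyl)oxy]-[1,1':4',1''-terphenyl]-2'-yl (3S)-3-(acetyloxy)butanoate
Product: 23 3',4,4'',6'-tetrahydroxy-5'-[(3-phenylpropanoyl)oxy]-[1,1':4',1''-terphenyl]-2'-yl (3S)-3-(acetyloxy)butanoate
Conditions: H2 (1 atm), 10% Pd/C, EtOAc/THF, rt
Reagents that add atoms: none
Why: Hydrogenolysis of the four benzyl aryl ethers under neutral, base-free conditions leaves both aryl esters, the acetate and the (S) centre intact and gives no chance for acyl migration.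

**Compound list**
1 | benzyl acetoacetate | CC(=O)CC(=O)OCc1ccccc1 | starting material
2 | benzyl (3S)-3-hydroxybutanoate | C[C@H](O)CC(=O)OCc1ccccc1 | intermediate
3 | benzyl (3S)-3-(acetyloxy)butanoate | CC(=O)O[C@@H](C)CC(=O)OCc1ccccc1 | intermediate
4 | (3S)-3-(acetyloxy)butanoic acid | CC(=O)O[C@@H](C)CC(=O)O | intermediate
5 | 2,5-dihydroxybenzaldehyde | O=Cc1cc(O)ccc1O | starting material
6 | 2,5-bis(benzyloxy)benzaldehyde | O=Cc1cc(OCc2ccccc2)ccc1OCc1ccccc1 | intermediate
7 | 2,5-bis(benzyloxy)phenyl formate | O=COc1cc(OCc2ccccc2)ccc1OCc1ccccc1 | intermediate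
8 | 2,5-bis(benzyloxy)phenol | Oc1cc(OCc2ccccc2)ccc1OCc1ccccc1 | intermediate
9 | 1,4-bis(benzyloxy)-2-(methoxymethoxy)benzene | COCOc1cc(OCc2ccccc2)ccc1OCc1ccccc1 | intermediate
10 | 1,4-bis(benzyloxy)-2-bromo-5-(methoxymethoxy)benzene | COCOc1cc(OCc2ccccc2)c(Br)cc1OCc1ccccc1 | intermediate
11 | [2,5-bis(benzyloxy)-4-(methoxymethoxy)phenyl]lithium (aryllithium) | COCOc1cc(OCc2ccccc2)c([Li])cc1OCc1ccccc1 | intermediate
12 | dimethyl [2,5-bis(benzyloxy)-4-(methoxymethoxy)phenyl]boronate | COCOc1cc(OCc2ccccc2)c(B(OC)OC)cc1OCc1ccccc1 | intermediate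
13 | 2,5-bis(benzyloxy)-4-(methoxymethoxy)phenol | COCOc1cc(OCc2ccccc2)c(O)cc1OCc1ccccc1 | intermediate
14 | tert-butyl{[2,5-bis(benzyloxy)-4-(methoxymethoxy)phenyl]oxy}dimethylsilane | COCOc1cc(OCc2ccccc2)c(O[Si](C)(C)C(C)(C)C)cc1OCc1ccccc1 | intermediate
15 | tert-butyl{[2,5-bis(benzyloxy)-3,6-dibromo-4-(methoxymethoxy)phenyl]oxy}dimethylsilane | COCOc1c(Br)c(OCc2ccccc2)c(O[Si](C)(C)C(C)(C)C)c(Br)c1OCc1ccccc1 | intermediate
16 | 4-(benzyloxy)phenylboronic acid | OB(O)c1ccc(OCc2ccccc2)cc1 | starting material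
17 | tert-butyl{[3',4,4'',6'-tetrakis(benzyloxy)-5'-(methoxymethoxy)-[1,1':4',1''-terphenyl]-2'-yl]oxy}dimethylsilane | COCOc1c(-c2ccc(OCc3ccccc3)cc2)c(OCc2ccccc2)c(O[Si](C)(C)C(C)(C)C)c(-c2ccc(OCc3ccccc3)cc2)c1OCc1ccccc1 | intermediate
18 | 3',4,4'',6'-tetrakis(benzyloxy)-5'-(methoxymethoxy)-[1,1':4',1''-terphenyl]-2'-ol | COCOc1c(-c2ccc(OCc3ccccc3)cc2)c(OCc2ccccc2)c(O)c(-c2ccc(OCc3ccccc3)cc2)c1OCc1ccccc1 | intermediate
19 | 3-phenylpropanoyl chloride | O=C(Cl)CCc1ccccc1 | starting material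
20 | 3',4,4'',6'-tetrakis(benzyloxy)-5'-(methoxymethoxy)-[1,1':4',1''-terphenyl]-2'-yl 3-phenylpropanoate | COCOc1c(-c2ccc(OCc3ccccc3)cc2)c(OCc2ccccc2)c(OC(=O)CCc2ccccc2)c(-c2ccc(OCc3ccccc3)cc2)c1OCc1ccccc1 | intermediate
21 | 3',4,4'',6'-tetrakis(benzyloxy)-5'-hydroxy-[1,1':4',1''-terphenyl]-2'-yl 3-phenylpropanoate | Oc1c(-c2ccc(OCc3ccccc3)cc2)c(OCc2ccccc2)c(OC(=O)CCc2ccccc2)c(-c2ccc(OCc3ccccc3)cc2)c1OCc1ccccc1 | intermediate
22 | 3',4,4'',6'-tetrakis(benzyloxy)-5'-[(3-phenylpropanoyl)oxy]-[1,1':4',1''-terphenyl]-2'-yl (3S)-3-(acetyloxy)butanoate | CC(=O)O[C@@H](C)CC(=O)Oc1c(OCc2ccccc2)c(-c2ccc(OCc3ccccc3)cc2)c(OC(=O)CCc2ccccc2)c(OCc2ccccc2)c1-c1ccc(OCc2ccccc2)cc1 | intermediate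
23 | 3',4,4'',6'-tetrahydroxy-5'-[(3-phenylpropanoyl)oxy]-[1,1':4',1''-terphenyl]-2'-yl (3S)-3-(acetyloxy)butanoate (CNP0332078.1) | CC(=O)O[C@@H](C)CC(=O)Oc1c(O)c(-c2ccc(O)cc2)c(OC(=O)CCc2ccccc2)c(O)c1-c1ccc(O)cc1 | target

**Step count**
Total: 16 steps (3 for the acid, 13 for the aromatic core and endgame). Longest linear sequence: 13 steps (5 → 23, steps 4 to 16).

**Three steps most likely to fail, with fallbacks**

Step 10 (twofold bromination of 14). The ring carries four oxygens and may be over-oxidised to a quinone, or lose the silyl or MOM group, before the second bromine enters. The fallback sets out from 13 and carries the first ester in place of the silyl ether. Phenol 13 is acylated with 19 (Et3N, DMAP, CH2Cl2) to give 2,5-bis(benzyloxy)-4-(methoxymethoxy)phenyl 3-phenylpropanoate F1, whose acyloxy group makes the ring less oxidisable and has no Si–O bond to lose. NBS in DMF then gives 2,5-bis(benzyloxy)-3,6-dibromo-4-(methoxymethoxy)phenyl 3-phenylpropanoate F2. A twofold Suzuki coupling with 16 under anhydrous conditions (Pd(OAc)2, SPhos, powdered K3PO4, toluene, 90 °C) spares the hindered aryl ester and comes back to the route at 20.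

Step 11 (twofold Suzuki coupling of 15). The second coupling may stall at the mono-aryl stage, or give protodebromination, on so electron-rich and hindered a bromide. The fallback sets out from 8 and does the coupling at the electron-poor quinone oxidation level. Phenol 8 is oxidised with (KSO3)2NO (KH2PO4 buffer, acetone/H2O) to 2,5-bis(benzyloxy)-1,4-benzoquinone F3. Br2 with NaOAc in AcOH/CHCl3 gives 2,5-bis(benzyloxy)-3,6-dibromo-1,4-benzoquinone F4. Coupling with 16 (Pd(dppf)Cl2, K3PO4, dioxane, 80 °C) gives 2,5-bis(benzyloxy)-3,6-bis[4-(benzyloxy)phenyl]-1,4-benzoquinone F5. Reduction with Na2S2O4 in THF/H2O gives 2,5-bis(benzyloxy)-3,6-bis[4-(benzyloxy)phenyl]benzene-1,4-diol F6. Mono-acylation with 1.0 equiv of 19 (Et3N, CH2Cl2, −20 °C) is statistical; the mono-ester is separated and diol and diester are recycled. This comes back to the route at 21.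

Step 15 (Steglich esterification with 4). The activated β-acetoxy acid can lose acetate by elimination to a crotonate before the hindered phenol attacks. The fallback sets out from 2 and brings in the acetyl group only after the coupling. Alcohol 2 is silylated (TBSCl, imidazole, DMF) to benzyl (3S)-3-[(tert-butyldimethylsilyl)oxy]butanoate F7. Hydrogenolysis (H2, Pd/C, EtOAc) gives (3S)-3-[(tert-butyldimethylsilyl)oxy]butanoic acid F8, whose silyloxy group is a poor leaving group. DCC/DMAP coupling with 21 gives the (3S)-3-silyloxybutanoate ester of 21 F9. HF·pyridine in THF gives the (3S)-3-hydroxybutanoate ester of 21 F10. Ac2O, pyridine and DMAP (cat.) at 0 °C then come back to the route at 22.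

**Further compounds**
F1 | step 10 | 2,5-bis(benzyloxy)-4-(methoxymethoxy)phenyl 3-phenylpropanoate | O=C(CCc1ccccc1)Oc1cc(OCc2ccccc2)c(OCOC)cc1OCc1ccccc1
F2 | step 10 | 2,5-bis(benzyloxy)-3,6-dibromo-4-(methoxymethoxy)phenyl 3-phenylpropanoate | O=C(CCc1ccccc1)Oc1c(Br)c(OCc2ccccc2)c(OCOC)c(Br)c1OCc1ccccc1
F3 | step 11 | 2,5-bis(benzyloxy)-1,4-benzoquinone | O=C1C=C(OCc2ccccc2)C(=O)C=C1OCc1ccccc1
F4 | step 11 | 2,5-bis(benzyloxy)-3,6-dibromo-1,4-benzoquinone | O=C1C(Br)=C(OCc2ccccc2)C(=O)C(Br)=C1OCc1ccccc1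
F5 | step 11 | 2,5-bis(benzyloxy)-3,6-bis[4-(benzyloxy)phenyl]-1,4-benzoquinone | O=C1C(-c2ccc(OCc3ccccc3)cc2)=C(OCc2ccccc2)C(=O)C(-c2ccc(OCc3ccccc3)cc2)=C1OCc1ccccc1
F6 | step 11 | 2,5-bis(benzyloxy)-3,6-bis[4-(benzyloxy)phenyl]benzene-1,4-diol | Oc1c(-c2ccc(OCc3ccccc3)cc2)c(OCc2ccccc2)c(O)c(-c2ccc(OCc3ccccc3)cc2)c1OCc1ccccc1
F7 | step 15 | benzyl (3S)-3-[(tert-butyldimethylsilyl)oxy]butanoate | C[C@H](O[Si](C)(C)C(C)(C)C)CC(=O)OCc1ccccc1
F8 | step 15 | (3S)-3-[(tert-butyldimethylsilyl)oxy]butanoic acid | C[C@H](O[Si](C)(C)C(C)(C)C)CC(=O)O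
F9 | step 15 | 3',4,4'',6'-tetrakis(benzyloxy)-5'-[(3-phenylpropanoyl)oxy]-[1,1':4',1''-terphenyl]-2'-yl (3S)-3-[(tert-butyldimethylsilyl)oxy]butanoate | C[C@H](O[Si](C)(C)C(C)(C)C)CC(=O)Oc1c(OCc2ccccc2)c(-c2ccc(OCc3ccccc3)cc2)c(OC(=O)CCc2ccccc2)c(OCc2ccccc2)c1-c1ccc(OCc2ccccc2)cc1
F10 | step 15 | 3',4,4'',6'-tetrakis(benzyloxy)-5'-[(3-phenylpropanoyl)oxy]-[1,1':4',1''-terphenyl]-2'-yl (3S)-3-hydroxybutanoate | C[C@H](O)CC(=O)Oc1c(OCc2ccccc2)c(-c2ccc(OCc3ccccc3)cc2)c(OC(=O)CCc2ccccc2)c(OCc2ccccc2)c1-c1ccc(OCc2ccccc2)cc1
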